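**Retrosynthetic overview**

1. Target ← oxidation of the C2' carbinol (last step, so the labile C1' centre never meets base) ← C1' senecioate ← 8-(1,2-bis-silyloxyalkyl)-7-methoxycoumarin with orthogonal silyl ethers (TES on C1'–O, TBS on C2'–O).
2. Pyranone ring B (O1, C2, C3, C4, C4a, C8a) ← salicylaldehyde by O-acylation and intramolecular Wittig reaction with Ph3P=C=C=O; C4 ← ortho-formylation of the phenol at C4a.
3. Benzene ring A (C4a, C5, C6, C7, C8, C8a) ← cyclobutenone + chiral 1-methoxyalkyne by thermal benzannulation (C8–C8a, C6–C7, then C4a–C8a). The strategy rests on the four contiguous substituents of ring A, above all the C8 side chain lodged between C7–OMe and C8a–O1: a 2-alkylresorcinol monoether, which is what a vinylketene and an alkoxyalkyne assemble.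
4. Ynol ether ← Felkin–Anh addition of lithium methoxyacetylide to (S)-2-silyloxy-3-methylbutanal (from (S)-2-hydroxy-3-methylbutanoic acid); the chiral-pool centre (C2') sets C1' as R and is erased in the last step.
5. Ring order: ring A (step 8), then ring B (step 10).

Key step: step 8

Remark (assumption on the chemistry): the C2' oxygen is carried as a TBS ether and the C1' oxygen as a TES ether, so that C1' can be unmasked first and C2' later with HF·pyridine beside the ester. Locants follow coumarin numbering; C1' is the benzylic carbon and C2' the future ketone carbon.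

**Route**

Step 1
Reactants: 1 (S)-2-hydroxy-3-methylbutanoic acid
Product: 2 methyl (S)-2-hydroxy-3-methylbutanoate
Conditions: MeOH, H2SO4 (cat.), reflux
Reagents that add atoms: methanol, CO
Why: Fischer esterification; acid catalysis in methanol neither enolises nor ionises the α-hydroxy centre, so C2 stays S.

Step 2
Reactants: 2 methyl (S)-2-hydroxy-3-methylbutanoate
Product: 3 methyl (S)-2-(tert-butyldimethylsilyloxy)-3-methylbutanoate
Conditions: TBSCl, imidazole, DMF, rt
Reagents that add atoms: tert-butyldimethylsilyl chloride, CC(C)(C)[Si](C)(C)Cl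
Why: Imidazole-promoted O-silylation of a secondary alcohol; the bulky, non-chelating silyl ether is also what later favours Felkin–Anh over chelation control.

Step 3
Reactants: 3 methyl (S)-2-(tert-butyldimethylsilyloxy)-3-methylbutanoate
Product: 4 (S)-2-(tert-butyldimethylsilyloxy)-3-methylbutanal
Conditions: i-Bu2AlH, CH2Cl2, −78 °C; MeOH, then aq. potassium sodium tartrate (KNaC4H4O6)
Reagents that add atoms: none
Why: Partial ester reduction with i-Bu2AlH at −78 °C reliably stops at the aldehyde for α-silyloxy esters; the configurationally sensitive aldehyde is used crude at once.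

Step 4
Reactants: 4 (S)-2-(tert-butyldimethylsilyloxy)-3-methylbutanal; 5 chloroacetaldehyde dimethyl acetal
Product: 7 (3R,4S)-4-(tert-butyldimethylsilyloxy)-1-methoxy-5-methylhex-1-yn-3-ol, via lithium methoxyacetylide 6 (not isolated)
Conditions: 5, LiNEt2 (3 equiv, from Et2NH and n-BuLi), THF, 0 °C; then 4, −78 °C; aq. NaH2PO4/Na2HPO4 buffer added at −78 °C
Reagents that add atoms: chloroacetaldehyde dimethyl acetal (reactant 5), COC(OC)CCl
Why: LiNEt2 converts 5 into lithium methoxyacetylide 6, which undergoes 1,2-addition to the aldehyde under polar Felkin–Anh control (attack anti to the C–OSi bond and past H, not isopropyl), setting C3 as R in the 3,4-anti product; the minor syn epimer is removed by chromatography on Et3N-deactivated silica.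

Step 5
Reactants: 7 (3R,4S)-4-(tert-butyldimethylsilyloxy)-1-methoxy-5-methylhex-1-yn-3-ol
Product: 8 (3R,4S)-4-(tert-butyldimethylsilyloxy)-1-methoxy-5-methyl-3-(triethylsilyloxy)hex-1-yne
Conditions: TESCl, imidazole, DMAP (cat.), CH2Cl2, 0 °C
Reagents that add atoms: chlorotriethylsilane, CC[Si](Cl)(CC)CC
Why: O-silylation under buffered, non-acidic conditions protects the propargylic alcohol without protonating the acid-sensitive ynol ether, and no stereocenter is touched.

Step 6
Reactants: 9 3-oxocyclobutanecarboxylic acid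
Product: 10 3-bromocyclobutanone
Conditions: HgO, Br2, MgSO4, CH2Cl2, reflux
Reagents that add atoms: bromine, BrBr
Why: Cristol–Firth modification of the Hunsdiecker reaction (radical bromodecarboxylation), the established entry to this β-bromo ketone.

Step 7
Reactants: 10 3-bromocyclobutanone
Product: 11 cyclobut-2-en-1-one
Conditions: n-Bu3N, rt; vacuum transfer into a −78 °C trap, used at once as a cold toluene solution
Reagents that add atoms: none
Why: Amine-induced E1cB dehydrobromination of a β-bromo ketone; the high-boiling amine lets the volatile, polymerisation-prone enone be distilled away from the salt.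

Step 8
Reactants: 8 (3R,4S)-4-(tert-butyldimethylsilyloxy)-1-methoxy-5-methyl-3-(triethylsilyloxy)hex-1-yne; 11 cyclobut-2-en-1-one
Product: 16 2-[(1R,2S)-2-(tert-butyldimethylsilyloxy)-3-methyl-1-(triethylsilyloxy)butyl]-3-methoxyphenol, via vinylketene 12 (not isolated), via 4-vinylcyclobutenone 13 (not isolated), via dienylketene 14 (not isolated), via cyclohexa-2,4-dienone 15 (not isolated)
Conditions: 11 (3 equiv, in portions), toluene, BHT (trace), sealed tube, 80 °C then 110 °C
Reagents that add atoms: cyclobut-2-en-1-one (reactant 11), O=C1C=CC1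
Why: Danheiser benzannulation: at 80 °C 11 undergoes 4π electrocyclic opening to vinylketene 12, whose ketene C=C adds [2+2] across ynol ether 8 to give 4-vinylcyclobutenone 13, which reopens (4π) to the cis-dienylketene 14, cyclises to dienone 15 and tautomerises to phenol 16. The closest known reaction type is the thermal annulation of cyclobutenones with 1-alkoxyalkynes to resorcinol monoethers. The only ring closed, benzene ring A, is formed by thermal disrotatory 6π electrocyclisation of 14 (bond C4a–C8a), after the [2+2] event has made the two intermolecular bonds C8–C8a and C6–C7. No stereocenter is created in 16 (the ring CH of 13 is transient), and because the cascade runs in neutral toluene with no acid, base or metal, the former propargylic carbon arrives as C1' (R) with C2' (S) intact. The step needs regiocontrol in the [2+2] addition, and the ynol ether itself provides it: donation from the methoxy oxygen makes the chain-bearing alkyne carbon the nucleophilic one, so it attacks the electrophilic ketene carbonyl carbon, which puts the side chain next to the new OH and the OMe on its other side. A methyl ynol ether has no β-hydrogen through which to lose an alkene by retro-ene fragmentation, so 8 should tolerate the heating.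

Step 9
Reactants: 16 2-[(1R,2S)-2-(tert-butyldimethylsilyloxy)-3-methyl-1-(triethylsilyloxy)butyl]-3-methoxyphenol
Product: 18 3-[(1R,2S)-2-(tert-butyldimethylsilyloxy)-3-methyl-1-(triethylsilyloxy)butyl]-2-hydroxy-4-methoxybenzaldehyde, via 6-(hydroxymethyl)phenol 17 (not isolated)
Conditions: MgCl2, Et3N, (CH2O)n, THF, reflux; aq. NH4Cl
Reagents that add atoms: paraformaldehyde (as formaldehyde), C=O
Why: Casnati–Skattebøl ortho-formylation: the magnesium phenoxide delivers coordinated formaldehyde only to the free ortho carbon (future C4a), and the hydroxymethyl intermediate 17 is oxidised to the aldehyde by hydride transfer to a second formaldehyde, under mildly basic conditions that should spare both silyl ethers.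

Step 10
Reactants: 18 3-[(1R,2S)-2-(tert-butyldimethylsilyloxy)-3-methyl-1-(triethylsilyloxy)butyl]-2-hydroxy-4-methoxybenzaldehyde
Product: 20 8-[(1R,2S)-2-(tert-butyldimethylsilyloxy)-3-methyl-1-(triethylsilyloxy)butyl]-7-methoxy-2H-chromen-2-one, via aryl phosphoranylideneacetate 19 (not isolated)
Conditions: Ph3P=C=C=O, toluene, 90 °C
Reagents that add atoms: (triphenylphosphoranylidene)ketene (Bestmann ylide), O=C=C=P(c1ccccc1)(c1ccccc1)c1ccccc1
Why: The phenol O–H adds across the ketene C=C of the Bestmann ylide to give ester ylide 19 held beside the aldehyde, and the intramolecular Wittig olefination then closes ring B with the necessarily cis C3=C4 bond under neutral conditions.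

Step 11
Reactants: 20 8-[(1R,2S)-2-(tert-butyldimethylsilyloxy)-3-methyl-1-(triethylsilyloxy)butyl]-7-methoxy-2H-chromen-2-one
Product: 21 8-[(1R,2S)-2-(tert-butyldimethylsilyloxy)-1-hydroxy-3-methylbutyl]-7-methoxy-2H-chromen-2-one
Conditions: HF·pyridine, pyridine, THF, 0 °C
Reagents that add atoms: none
Why: Selective desilylation: pyridine-buffered HF·pyridine cleaves a triethylsilyl ether far faster than a hindered secondary TBS ether, and the buffered medium avoids ionising the electron-rich benzylic C1'–O bond, so C1' keeps its configuration.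

Step 12
Reactants: 21 8-[(1R,2S)-2-(tert-butyldimethylsilyloxy)-1-hydroxy-3-methylbutyl]-7-methoxy-2H-chromen-2-one; 22 3-methylbut-2-enoic acid
Product: 24 (1R,2S)-2-(tert-butyldimethylsilyloxy)-1-(7-methoxy-2-oxo-2H-chromen-8-yl)-3-methylbutyl 3-methylbut-2-enoate, via O-acylisourea 23 (not isolated)
Conditions: 22, DCC, DMAP, CH2Cl2, 0 °C to rt
Reagents that add atoms: 3-methylbut-2-enoic acid (reactant 22), CC(C)=CC(=O)O
Why: Steglich esterification: DMAP-catalysed acyl transfer from O-acylisourea 23 acylates the benzylic alcohol on oxygen with retention at C1' (its C–O bond is not broken), and the absence of a trialkylamine limits deconjugation of the senecioyl group.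

Step 13
Reactants: 24 (1R,2S)-2-(tert-butyldimethylsilyloxy)-1-(7-methoxy-2-oxo-2H-chromen-8-yl)-3-methylbutyl 3-methylbut-2-enoate
Product: 25 (1R,2S)-2-hydroxy-1-(7-methoxy-2-oxo-2H-chromen-8-yl)-3-methylbutyl 3-methylbut-2-enoate
Conditions: HF·pyridine, THF, 0 °C to rt (polypropylene vessel)
Reagents that add atoms: none
Why: Fluoride-mediated desilylation under acidic conditions frees the C2' hydroxyl without ever forming an alkoxide, which should suppress 1,2-migration of the neighbouring senecioyl group and spare ester and lactone; the alcohol is oxidised without delay.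

Step 14
Reactants: 25 (1R,2S)-2-hydroxy-1-(7-methoxy-2-oxo-2H-chromen-8-yl)-3-methylbutyl 3-methylbut-2-enoate
Product: 26 (1R)-1-(7-methoxy-2-oxo-2H-chromen-8-yl)-3-methyl-2-oxobutyl 3-methylbut-2-enoate (CNP0130048.1)
Conditions: Dess–Martin periodinane, CH2Cl2, 0 °C to rt; aq. Na2S2O3/NaHCO3 work-up
Reagents that add atoms: none
Why: Dess–Martin oxidation turns the C2' carbinol into the ketone under neutral, non-enolising conditions, so the now acidic C1'–H (benzylic, α-keto, α-acyloxy) should not epimerise; the auxiliary C2' stereocenter is erased here.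

**Compound list**

1 | (S)-2-hydroxy-3-methylbutanoic acid | CC(C)[C@H](O)C(=O)O | starting material
2 | methyl (S)-2-hydroxy-3-methylbutanoate | CC(C)[C@H](O)C(=O)OC | intermediate
3 | methyl (S)-2-(tert-butyldimethylsilyloxy)-3-methylbutanoate | CC(C)[C@H](O[Si](C)(C)C(C)(C)C)C(=O)OC | intermediate
4 | (S)-2-(tert-butyldimethylsilyloxy)-3-methylbutanal | CC(C)[C@H](O[Si](C)(C)C(C)(C)C)C=O | intermediate
5 | chloroacetaldehyde dimethyl acetal | COC(OC)CCl | starting material
6 | lithium methoxyacetylide | COC#C[Li] | intermediate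
7 | (3R,4S)-4-(tert-butyldimethylsilyloxy)-1-methoxy-5-methylhex-1-yn-3-ol | COC#C[C@@H](O)[C@@H](O[Si](C)(C)C(C)(C)C)C(C)C | intermediate
8 | (3R,4S)-4-(tert-butyldimethylsilyloxy)-1-methoxy-5-methyl-3-(triethylsilyloxy)hex-1-yne | COC#C[C@@H](O[Si](CC)(CC)CC)[C@@H](O[Si](C)(C)C(C)(C)C)C(C)C | intermediate
9 | 3-oxocyclobutanecarboxylic acid | O=C1CC(C(=O)O)C1 | starting material
10 | 3-bromocyclobutanone | O=C1CC(Br)C1 | intermediate
11 | cyclobut-2-en-1-one | O=C1C=CC1 | intermediate
12 | vinylketene (buta-1,3-dien-1-one) | C=CC=C=O | intermediate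
13 | 2-[(1R,2S)-2-(tert-butyldimethylsilyloxy)-3-methyl-1-(triethylsilyloxy)butyl]-3-methoxy-4-vinylcyclobut-2-en-1-one (ring C4 epimers) | COC1=C([C@@H](O[Si](CC)(CC)CC)[C@@H](O[Si](C)(C)C(C)(C)C)C(C)C)C(=O)C1C=C | intermediate
14 | (3E)-2-[(1R,2S)-2-(tert-butyldimethylsilyloxy)-3-methyl-1-(triethylsilyloxy)butyl]-3-methoxyhexa-1,3,5-trien-1-one (ketene carbon and vinyl group cis) | O=C=C([C@@H](O[Si](CC)(CC)CC)[C@@H](O[Si](C)(C)C(C)(C)C)C(C)C)/C(OC)=C\C=C | intermediate
15 | 2-[(1R,2S)-2-(tert-butyldimethylsilyloxy)-3-methyl-1-(triethylsilyloxy)butyl]-3-methoxycyclohexa-2,4-dien-1-one | COC1=C([C@@H](O[Si](CC)(CC)CC)[C@@H](O[Si](C)(C)C(C)(C)C)C(C)C)C(=O)CC=C1 | intermediate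
16 | 2-[(1R,2S)-2-(tert-butyldimethylsilyloxy)-3-methyl-1-(triethylsilyloxy)butyl]-3-methoxyphenol | COc1cccc(O)c1[C@@H](O[Si](CC)(CC)CC)[C@@H](O[Si](C)(C)C(C)(C)C)C(C)C | intermediate
17 | 2-[(1R,2S)-2-(tert-butyldimethylsilyloxy)-3-methyl-1-(triethylsilyloxy)butyl]-6-(hydroxymethyl)-3-methoxyphenol | COc1ccc(CO)c(O)c1[C@@H](O[Si](CC)(CC)CC)[C@@H](O[Si](C)(C)C(C)(C)C)C(C)C | intermediate
18 | 3-[(1R,2S)-2-(tert-butyldimethylsilyloxy)-3-methyl-1-(triethylsilyloxy)butyl]-2-hydroxy-4-methoxybenzaldehyde | COc1ccc(C=O)c(O)c1[C@@H](O[Si](CC)(CC)CC)[C@@H](O[Si](C)(C)C(C)(C)C)C(C)C | intermediate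
19 | 2-[(1R,2S)-2-(tert-butyldimethylsilyloxy)-3-methyl-1-(triethylsilyloxy)butyl]-6-formyl-3-methoxyphenyl (triphenylphosphoranylidene)acetate | COc1ccc(C=O)c(OC(=O)C=P(c2ccccc2)(c2ccccc2)c2ccccc2)c1[C@@H](O[Si](CC)(CC)CC)[C@@H](O[Si](C)(C)C(C)(C)C)C(C)C | intermediate
20 | 8-[(1R,2S)-2-(tert-butyldimethylsilyloxy)-3-methyl-1-(triethylsilyloxy)butyl]-7-methoxy-2H-chromen-2-one | COc1ccc2ccc(=O)oc2c1[C@@H](O[Si](CC)(CC)CC)[C@@H](O[Si](C)(C)C(C)(C)C)C(C)C | intermediate
21 | 8-[(1R,2S)-2-(tert-butyldimethylsilyloxy)-1-hydroxy-3-methylbutyl]-7-methoxy-2H-chromen-2-one | COc1ccc2ccc(=O)oc2c1[C@@H](O)[C@@H](O[Si](C)(C)C(C)(C)C)C(C)C | intermediate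
22 | 3-methylbut-2-enoic acid | CC(C)=CC(=O)O | starting material
23 | O-(3-methylbut-2-enoyl)-N,N'-dicyclohexylisourea | CC(C)=CC(=O)OC(=NC1CCCCC1)NC1CCCCC1 | intermediate
24 | (1R,2S)-2-(tert-butyldimethylsilyloxy)-1-(7-methoxy-2-oxo-2H-chromen-8-yl)-3-methylbutyl 3-methylbut-2-enoate | COc1ccc2ccc(=O)oc2c1[C@@H](OC(=O)C=C(C)C)[C@@H](O[Si](C)(C)C(C)(C)C)C(C)C | intermediate
25 | (1R,2S)-2-hydroxy-1-(7-methoxy-2-oxo-2H-chromen-8-yl)-3-methylbutyl 3-methylbut-2-enoate | COc1ccc2ccc(=O)oc2c1[C@@H](OC(=O)C=C(C)C)[C@@H](O)C(C)C | intermediate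
26 | (1R)-1-(7-methoxy-2-oxo-2H-chromen-8-yl)-3-methyl-2-oxobutyl 3-methylbut-2-enoate (CNP0130048.1) | COc1ccc2ccc(=O)oc2c1[C@@H](OC(=O)C=C(C)C)C(=O)C(C)C | target

**Step count and risks**

Total step count: 14. Longest linear sequence: 12 steps (steps 1–5 and 8–14, from compound 1); steps 6–7 form the short cyclobutenone branch.

Steps most likely to fail:

1. Step 8 (benzannulation).
   - What may go wrong: polymerisation or dimerisation of cyclobutenone and vinylketene may outrun the [2+2] addition to an alkyne that is shielded by its α-branched bis-silyloxy chain. The second ring opening may stall at the vinylcyclobutenone stage. Surplus ketene may O-acylate the product phenol (a brief K2CO3/MeOH treatment of the crude should reverse this). Prolonged heating may cause thermal loss of triethylsilanol from the ortho-hydroxybenzyl silyl ether.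
   - Fallback (sets out from aldehyde 4, returns at phenol 16): commercial 2-bromo-3-methoxyphenol would be O-allylated (allyl bromide, K2CO3, acetone) to 1-(allyloxy)-2-bromo-3-methoxybenzene F1. Bromine–lithium exchange (n-BuLi, THF, −78 °C) and addition to 4 at −78 °C should give, again under Felkin–Anh control, (1R,2S)-1-[2-(allyloxy)-6-methoxyphenyl]-2-(tert-butyldimethylsilyloxy)-3-methylbutan-1-ol F2. Silylation (TESOTf, 2,6-lutidine, CH2Cl2, −78 °C) would give {(1R,2S)-1-[2-(allyloxy)-6-methoxyphenyl]-2-(tert-butyldimethylsilyloxy)-3-methylbutoxy}triethylsilane F3, and deallylation with Pd(PPh3)4 and morpholine in THF would deliver 16.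

2. Step 9 (ortho-formylation).
   - What may go wrong: the magnesium phenoxide may expel the benzylic silyloxy group on heating (quinone methide formation), the triethylsilyl group may be lost, or the crowded phenoxide may simply fail to take up formaldehyde.
   - Fallback (sets out from phenol 16, returns at coumarin 20, bypassing 18): esterification of 16 with propiolic acid (DCC, CH2Cl2, −20 °C) would give 2-[(1R,2S)-2-(tert-butyldimethylsilyloxy)-3-methyl-1-(triethylsilyloxy)butyl]-3-methoxyphenyl propiolate F4. Intramolecular 6-endo hydroarylation catalysed by Ph3PAuCl/AgSbF6 in 1,2-dichloroethane at rt can close only at the free ortho carbon, which is para to the methoxy group, and would give 20 directly.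

3. Step 4 (acetylide addition).
   - What may go wrong: facial selectivity of the lithium acetylide addition to the α-silyloxy aldehyde may be modest, and the aldehyde may partly epimerise at its α-carbon under the lithium amide/alkoxide conditions.
   - Fallback (sets out from 7 as obtained, mixed with its epimer, and returns at 7): the mixture of 7 and (3S,4S)-4-(tert-butyldimethylsilyloxy)-1-methoxy-5-methylhex-1-yn-3-ol F5 would be oxidised with MnO2 (CH2Cl2, rt) to (S)-4-(tert-butyldimethylsilyloxy)-1-methoxy-5-methylhex-1-yn-3-one F6. Reagent-controlled reduction with (S)-2-methyl-CBS-oxazaborolidine and catecholborane (toluene, −78 °C), in which the slim methoxyethynyl group should act as the small substituent, is expected to return 7 as the (3R) carbinol.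

**Further compounds**

F1 | step 8 | 1-(allyloxy)-2-bromo-3-methoxybenzene | COc1cccc(OCC=C)c1Br
F2 | step 8 | (1R,2S)-1-[2-(allyloxy)-6-methoxyphenyl]-2-(tert-butyldimethylsilyloxy)-3-methylbutan-1-ol | COc1cccc(OCC=C)c1[C@@H](O)[C@@H](O[Si](C)(C)C(C)(C)C)C(C)C
F3 | step 8 | {(1R,2S)-1-[2-(allyloxy)-6-methoxyphenyl]-2-(tert-butyldimethylsilyloxy)-3-methylbutoxy}triethylsilane | COc1cccc(OCC=C)c1[C@@H](O[Si](CC)(CC)CC)[C@@H](O[Si](C)(C)C(C)(C)C)C(C)C
F4 | step 9 | 2-[(1R,2S)-2-(tert-butyldimethylsilyloxy)-3-methyl-1-(triethylsilyloxy)butyl]-3-methoxyphenyl propiolate | COc1cccc(OC(=O)C#C)c1[C@@H](O[Si](CC)(CC)CC)[C@@H](O[Si](C)(C)C(C)(C)C)C(C)C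
F5 | step 4 | (3S,4S)-4-(tert-butyldimethylsilyloxy)-1-methoxy-5-methylhex-1-yn-3-ol | COC#C[C@H](O)[C@@H](O[Si](C)(C)C(C)(C)C)C(C)C
F6 | step 4 | (S)-4-(tert-butyldimethylsilyloxy)-1-methoxy-5-methylhex-1-yn-3-one | COC#CC(=O)[C@@H](O[Si](C)(C)C(C)(C)C)C(C)C
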